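# Proposed synthesis of 2,4,7-tribromo-3-chloro-1H-indole (CNP0103640.0)

## Structural features

The target is 2,4,7-tribromo-3-chloro-1H-indole. A benzene ring (C3a, C4, C5, C6, C7, C7a) is fused through the C3a–C7a bond to a pyrrole ring (N1, C2, C3, C3a, C7a). Br sits on C2, C4 and C7 and Cl on C3. Only N1–H, C5–H and C6–H remain, and the molecule is flat with no stereocentre, axis or plane of chirality.

The pyrrole halogens follow the innate reactivity of an indole (C3 first, then C2). The mixed pair C3–Cl/C2–Br is therefore only a question of order, made slightly harder by the peri contact between C3–Cl and C4–Br.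

The real difficulty is the benzene ring. It is 1,2,3,4-tetrasubstituted (N1 on C7a, C3 on C3a, Br on C4, Br on C7), and C4 and C7 are the positions that electrophilic halogenation of an indole does not reach.

The fragile parts are the 2-halo-1H-indole unit (acid, light, hydrolysis towards an oxindole) and the three C–Br bonds. The C–Br bonds exclude Pd(0), halogen–metal exchange, stannyl radicals and hydrogenolysis late in the route.

The key step exploits one feature. The arc C4(Br)–C5H=C6H–C7(Br) is a locally C2-symmetric 1,4-dibromobuta-1,3-diene clipped onto both ends of C3a–C7a. That bond is at the same time the enamine C=C bond of the five-membered nitrogen ring. So the benzene ring, not the pyrrole ring, is the ring to be made.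

One-sentence test: a Diels–Alder/SO2-extrusion benzannulation of a symmetric 2,5-dibromothiophene S,S-dioxide onto the enamide C=C bond of a preformed five-membered nitrogen ring builds the dibrominated benzene ring. This sentence does not fit the default route, which buys the bromoarene and builds the pyrrole ring onto it.

## Logic of the disconnections

**11 ⇒ 10.**
- Cut: the C2–Br bond.
- Reason: C2 is the only activated position left once C3 is filled, and the most fragile function of the target appears last.
- Gain: one halogen and the acid-labile 2-haloindole unit are removed.
- Demand: one equivalent of a mild Br+ source, no acid build-up, and no exchange or migration of the C3 chlorine.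

**10 ⇒ 9.**
- Cut: the C3–Cl bond.
- Reason: C3 is the enamine β-carbon and the most nucleophilic site of 9, while the benzene ring is deactivated by two Br atoms.
- Gain: the halogen problem is reduced to the benzene ring alone.
- Demand: mono-chlorination next to the peri Br on C4, stopping before C2 reacts.

**9 ⇒ 8 ⇒ 7.**
- Change: the C2=C3 π bond is saturated retrosynthetically, and the N1–H bond is exchanged for an N1–C(=O)O-tBu bond.
- Reason: the five-membered ring reaches the oxidation level of a pyrroline, which has a single non-aromatic C=C bond exactly at C3a–C7a.
- Gain: the later 2π partner pays no aromaticity penalty and is an article of commerce.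
- Demand: the carbamate must leave only after the benzene ring is aromatic, and the dehydrogenation needs the free nitrogen lone pair.

**7 ⇒ 6 ⇒ 5 ⇒ 3 + 4 (key disconnection).**
- Cut: the bonds C3a–C4 and C7–C7a. Two hydrogens are put back on C3a and C7a (6), and an SO2 bridge is put back between C4 and C7 (5).
- Reason: the four-carbon arc with both Br atoms is a symmetric diene, so the orientation of the unsymmetrical alkene does not matter and both C–Br bonds are placed by construction.
- Gain: a bicyclic, tetrasubstituted arene falls apart into two monocyclic five-membered rings. Two C–C bonds and one ring are formed in one operation.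
- Demand: the cycloaddition must outrun dimerisation of 3, and 6 must be aromatised by loss of two hydrogens, not by loss of nitrogen from C7a or of HBr.

**3 ⇒ 2 ⇒ 1.**
- Cut: the two S=O bonds.
- Reason: oxidation at sulfur switches off the aromaticity of the thiophene and turns it into an electron-poor diene with a built-in leaving bridge.
- Gain: a bulk chemical with both Br atoms already in the right 1,4-relationship.
- Demand: an oxidant strong enough for an electron-poor sulfur, and a second oxidation fast enough that 2 does not accumulate.

## Other disconnections considered

Alternative 1: This is the first that comes to mind.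
- **Cut:** C3–C3a and N1–C2 of 9.
- **Forward key step:** Bartoli indole synthesis. 1,4-Dibromo-2-nitrobenzene A1 reacts with three equivalents of a vinyl Grignard reagent through the nitrosoarene A2. A [3,3]-shift into the only free ortho position follows, then the same two halogenations as in steps 5 and 6.
- **Step count:** this plan is shorter in steps, and that is conceded.
- **Grounds for preferring the chosen plan:**
  - The whole substitution pattern of the difficult ring is simply bought in A1, so the plan is the default answer and fails the first test.
  - Mechanistically it spends two of the three equivalents of organometallic as reductant and base.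
  - A2 can partition between O-attack (productive) and N-attack or reduction.
  - Both C–Br bonds lie ortho and meta to a nitro group in the presence of excess Grignard reagent, open to exchange and electron transfer.
  - The chosen plan forms the brominated ring under neutral, metal-free conditions. It is also modular, since any symmetric 2,5-dihalothiophene dioxide would give the matching 4,7-dihalo series.

Alternative 2:
- **Cut:** N1–C2 together with C3–Cl of 11.
- **Forward key step:** 5-endo-dig chlorocyclisation of 3,6-dibromo-2-(bromoethynyl)aniline A3 with an electrophilic chlorine source. This would close the pyrrole ring and place both pyrrole halogens at once. A3 would come from the gem-dibromoalkene A4 by dehydrobromination. A4 would come from 2-amino-3,6-dibromobenzaldehyde A5 by Ramirez/Corey–Fuchs olefination.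
- **Grounds for preferring the chosen plan:**
  - The elegant step solves the easy part (C2/C3).
  - The hard part is left intact: A5 carries the same 1,2,3,4-pattern as the target and would itself need a multistep preparation.
  - The chlorine electrophile meets a free aniline, whose nitrogen and para position (later C5) are more nucleophilic than an electron-poor bromoalkyne.
  - The aryl-stabilised vinyl cation favours chlorine on the bromine-bearing carbon, which is the wrong polarity for closure.
  - The sequence would be longer than the chosen route.

Alternative 3:
- **Cut:** one carbon is put back between N1 and C2 of 9, so the pyrrole ring derives from the pyridine ring of a quinoline by ring contraction.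
- **Forward sequence:**
  1. Bromination of the quinolinium ion at its innate positions gives 5,8-dibromoquinoline A6 (C5 and C8 map onto C4 and C7).
  2. N-oxidation gives A7.
  3. Photochemical rearrangement through the oxaziridine gives the 3,1-benzoxazepine A8.
  4. Acid-induced contraction gives the N-formylindole A9.
  5. Deformylation gives 9.
- **Grounds for preferring the chosen plan:**
  - With C2–H in A7, the oxaziridine has an open 1,2-hydrogen shift towards the lactam isomer.
  - The aryl C–Br bonds absorb in the same window, and the heavy atoms favour triplet deoxygenation over rearrangement.
  - The peri Br on C8 shields nitrogen in the N-oxidation.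
  - The step count is no lower, and a carbon atom is introduced only to be thrown away.

Key step: step 2

Remark (assumption): the target has no stereogenic element, so the request for a single enantiomer is met by the achiral compound itself. The stereocentres of the transient compounds 5 and 6 (racemic) are erased within the same step.

## Route

Step 1
Reactants: 1 2,5-dibromothiophene
Product: 3 2,5-dibromothiophene 1,1-dioxide, via 2,5-dibromothiophene 1-oxide 2 (not isolated)
Conditions: urea·H2O2 (6 equiv), (CF3CO)2O (4 equiv), MeCN, 0 °C → rt
Reagents that add atoms: urea–hydrogen peroxide, OO.NC(N)=O (both sulfone oxygens, passed on by trifluoroperacetic acid, OOC(=O)C(F)(F)F, formed from it in the flask)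
Why: Electrophilic S-oxidation of a thiophene with trifluoroperacetic acid, a peracid strong enough for the electron-poor sulfur of a dihalothiophene; the non-aromatic S-oxide 2 is oxidised faster than 1 and should not accumulate. The Br atoms on C2 and C5 slow the self-Diels–Alder dimerisation typical of simple thiophene dioxides, so 3 should be an isolable solid, and the C–Br bonds are inert to peracid.

Step 2
Reactants: 3 2,5-dibromothiophene 1,1-dioxide; 4 tert-butyl 2,3-dihydro-1H-pyrrole-1-carboxylate
Product: 7 tert-butyl 4,7-dibromoindoline-1-carboxylate, via 7-thianorbornene dioxide cycloadduct 5 (not isolated), via cis-tetrahydroindole diene 6 (not isolated)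
Conditions: 3 (1.15 equiv), 4 (1.0 equiv), 2,6-di-tert-butylpyridine (0.1 equiv), PhMe, 90 °C, N2 sweep; then DDQ (1.1 equiv), 0 °C → rt
Reagents that add atoms: none
Why: Reaction type: inverse-electron-demand Diels–Alder reaction of a halogenated thiophene S,S-dioxide with an electron-rich alkene, cheletropic extrusion of SO2, and quinone dehydrogenation of the resulting cyclohexa-1,3-diene in the same flask. The non-aromatic diene 3 has a low LUMO (sulfone, two Br) that matches the HOMO of the enecarbamate 4, and the bonds C3a–C4 and C7–C7a form in one concerted but asynchronous event in which the nucleophilic β-carbon of 4 (later C3a) leads. The only ring closed is the six-membered carbocycle, by an intermolecular suprafacial [4π+2π] cycloaddition that gives 5; loss of SO2 from 5 is a thermally allowed retro-cheletropic step that makes the sequence irreversible and leaves 6. The suprafacial addition to the cis-alkene of the five-membered ring sets H-3a and H-7a cis (racemic), the endo/exo position of the sulfone bridge is of no consequence, and all these centres are flattened again before isolation, so no stereocontrol is needed. No regioselectivity is needed either: 3 is C2v-symmetric, both orientations of 4 give the same 6, and the Br atoms end on C4 and C7 because they sit on the diene termini. The selectivity that is needed is chemoselectivity in the aromatisation of 6: loss of two hydrogens must beat loss of the carbamate nitrogen from C7a together with H-3a (which would open the five-membered ring) and loss of HBr. The substrate helps because N1 and H-3a are trans on the six-membered ring (no syn elimination), a carbamate anion is a poor leaving group without acid and both C–Br bonds are vinylic, and the conditions help through the hindered base, the removal of SO2 and the omission of any chromatography of 6. DDQ then abstracts hydride from C7a–H, which is α to nitrogen and conjugated with the diene, and the cation loses H-3a as a proton to give 7.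

Step 3
Reactants: 7 tert-butyl 4,7-dibromoindoline-1-carboxylate
Product: 8 4,7-dibromoindoline
Conditions: TFA, CH2Cl2, 0 °C → rt; aq. NaHCO3 work-up
Reagents that add atoms: none
Why: Acidolysis of a tert-butyl carbamate (loss of the tert-butyl cation as isobutene, then decarboxylation). The six-membered ring is now aromatic, so the acid-triggered ring opening that threatened 6 is no longer possible, and the aryl bromides are inert to TFA.

Step 4
Reactants: 8 4,7-dibromoindoline
Product: 9 4,7-dibromo-1H-indole
Conditions: DDQ (1.05 equiv), PhMe, rt
Reagents that add atoms: none
Why: Quinone dehydrogenation of an indoline: hydride abstraction from C2–H α to the free nitrogen gives the 3H-indolium ion, which loses a proton from C3 to give the aromatic pyrrole ring. The step needs the free nitrogen lone pair, which is why the carbamate is removed first.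

Step 5
Reactants: 9 4,7-dibromo-1H-indole
Product: 10 4,7-dibromo-3-chloro-1H-indole
Conditions: NCS (1.0 equiv), DMF, 0 °C → rt, dark
Reagents that add atoms: N-chlorosuccinimide, O=C1CCC(=O)N1Cl
Why: Electrophilic aromatic substitution at C3, the enamine β-carbon and most nucleophilic site of an indole. The benzene ring is deactivated by two Br atoms, and one equivalent of reagent at low temperature keeps C2 untouched.

Step 6
Reactants: 10 4,7-dibromo-3-chloro-1H-indole
Product: 11 2,4,7-tribromo-3-chloro-1H-indole (target)
Conditions: NBS (1.0 equiv), CH2Cl2, −20 → 0 °C, dark; aq. NaHCO3/Na2S2O3 work-up
Reagents that add atoms: N-bromosuccinimide, O=C1CCC(=O)N1Br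
Why: Electrophilic bromination of a 3-substituted indole at C2, either by direct attack or by attack at C3 and 1,2-shift of the better migrating Br in the 3-bromo-3-chloro-3H-indole. C2 is the only activated position left, and the cold, buffered work-up protects the acid- and light-sensitive 2-haloindole.

## Compound list

1 | 2,5-dibromothiophene | Brc1ccc(Br)s1 | starting material
2 | 2,5-dibromothiophene 1-oxide | O=S1C(Br)=CC=C1Br | intermediate (not isolated)
3 | 2,5-dibromothiophene 1,1-dioxide | O=S1(=O)C(Br)=CC=C1Br | intermediate
4 | tert-butyl 2,3-dihydro-1H-pyrrole-1-carboxylate (N-Boc-2-pyrroline) | CC(C)(C)OC(=O)N1CCC=C1 | starting material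
5 | tert-butyl 4,7-dibromo-2,3,3a,4,7,7a-hexahydro-1H-4,7-epithioindole-1-carboxylate 8,8-dioxide (racemic, cis ring fusion, endo/exo not defined) | CC(C)(C)OC(=O)N1CC[C@H]2[C@@H]1C1(Br)C=CC2(Br)S1(=O)=O | intermediate (not isolated)
6 | tert-butyl cis-4,7-dibromo-2,3,3a,7a-tetrahydro-1H-indole-1-carboxylate (racemic, one enantiomer drawn) | CC(C)(C)OC(=O)N1CC[C@H]2[C@@H]1C(Br)=CC=C2Br | intermediate (not isolated)
7 | tert-butyl 4,7-dibromoindoline-1-carboxylate | CC(C)(C)OC(=O)N1CCc2c(Br)ccc(Br)c21 | intermediate
8 | 4,7-dibromoindoline | Brc1ccc(Br)c2c1CCN2 | intermediate
9 | 4,7-dibromo-1H-indole | Brc1ccc(Br)c2[nH]ccc12 | intermediate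
10 | 4,7-dibromo-3-chloro-1H-indole | Clc1c[nH]c2c(Br)ccc(Br)c12 | intermediate
11 | 2,4,7-tribromo-3-chloro-1H-indole (achiral) | Clc1c(Br)[nH]c2c(Br)ccc(Br)c12 | target

## Step count and least certain steps

Total step count: 6. Longest linear sequence: 6 steps (1 → 3 → 7 → 8 → 9 → 10 → 11); 4 is purchased.

**Step 2 (key step).**
- Most likely failure: eliminative aromatisation of 6. Ionisation or anti elimination of the carbamate nitrogen from C7a together with H-3a opens the five-membered ring, because the gain in aromaticity is the same as for the wanted dehydrogenation.
- Second failure mode: a cycloaddition slowed by the Br atoms on the diene termini. Dimerisation of 3 or acid-induced oligomerisation of 4 could then take over.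
- Fallback: it sets out from 3 and comes back at 7. It changes the aromatisation from oxidative to eliminative.
  - O-silylation of commercial N-Boc-2-pyrrolidinone (TBSOTf, Et3N, CH2Cl2) would give the silyl ketene N,O-acetal tert-butyl 5-[(tert-butyldimethylsilyl)oxy]-2,3-dihydro-1H-pyrrole-1-carboxylate F1. This is a far more electron-rich 2π partner that should react with 3 at lower temperature.
  - After loss of SO2 it would give tert-butyl 4,7-dibromo-7a-[(tert-butyldimethylsilyl)oxy]-2,3,3a,7a-tetrahydro-1H-indole-1-carboxylate F2, in which C7a is the carbon of an N-Boc N,O-acetal.
  - Mild acid (PPTS) should ionise the C–O bond, as in N-acyliminium chemistry. Loss of the proton from C3a then gives 7 without any oxidant, and the nitrogen stays in place because a better leaving group is built in.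

**Step 1.**
- Most likely failure: a sluggish first oxidation of the electron-poor sulfur. The S-oxide 2 could then be consumed by self-cycloaddition before the second oxygen arrives, and the ring could be degraded by excess peracid.
- Fallback: it sets out from 1 and comes back at 3. It moves the oxidation to an electron-rich thiophene.
  - Double Br/Li exchange of 1 (n-BuLi) and quenching with TMSCl would give 2,5-bis(trimethylsilyl)thiophene F3.
  - Oxidation of F3 with mCPBA should run readily to 2,5-bis(trimethylsilyl)thiophene 1,1-dioxide F4.
  - Two-fold ipso-bromodesilylation (Br2, AgBF4, CH2Cl2) then gives 3.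

**Step 6.**
- Most likely failure: ipso attack of Br+ at C3, followed by migration or exchange of the wrong halogen (scrambling of Cl and Br between C2 and C3). Acid-induced decomposition of the product by traces of HBr is the other risk.
- Fallback: it sets out from 10 and comes back at 11. It replaces electrophilic substitution by C–H metalation.
  - Iridium-catalysed C–H borylation ([Ir(OMe)(cod)]2, dtbpy, B2pin2, THF) should take place at C2. This is the electronically preferred position of an N–H indole and the only C–H bond not flanked by Br.
  - The product would be 4,7-dibromo-3-chloro-2-(4,4,5,5-tetramethyl-1,3,2-dioxaborolan-2-yl)-1H-indole F5.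
  - Copper(II)-mediated bromodeboronation (CuBr2, MeOH/H2O) then places Br exactly where boron was and gives 11.

**Step 4.**
- Most likely failure: slow hydride abstraction from the electron-poor indoline. Charge-transfer complexation and oxidative coupling at nitrogen would then compete with clean dehydrogenation.
- Fallback: it sets out from 7 and comes back at 9. It dehydrogenates by halogenation/elimination at the protected stage.
  - Wohl–Ziegler bromination (NBS, AIBN, PhCF3, 80 °C) at the benzylic C3 would give tert-butyl 3,4,7-tribromoindoline-1-carboxylate F6.
  - Loss of HBr (2,4,6-collidine) would give tert-butyl 4,7-dibromo-1H-indole-1-carboxylate F7.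
  - Methanolysis of the activated indole carbamate (cat. K2CO3, MeOH, rt) gives 9.

## Further compounds

F1 | step 2 | tert-butyl 5-[(tert-butyldimethylsilyl)oxy]-2,3-dihydro-1H-pyrrole-1-carboxylate | CC(C)(C)OC(=O)N1CCC=C1O[Si](C)(C)C(C)(C)C
F2 | step 2 | tert-butyl 4,7-dibromo-7a-[(tert-butyldimethylsilyl)oxy]-2,3,3a,7a-tetrahydro-1H-indole-1-carboxylate (racemic, cis ring fusion) | CC(C)(C)OC(=O)N1CC[C@H]2[C@]1(O[Si](C)(C)C(C)(C)C)C(Br)=CC=C2Br
F3 | step 1 | 2,5-bis(trimethylsilyl)thiophene | C[Si](C)(C)c1ccc(s1)[Si](C)(C)C
F4 | step 1 | 2,5-bis(trimethylsilyl)thiophene 1,1-dioxide | C[Si](C)(C)C1=CC=C([Si](C)(C)C)S1(=O)=O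
F5 | step 6 | 4,7-dibromo-3-chloro-2-(4,4,5,5-tetramethyl-1,3,2-dioxaborolan-2-yl)-1H-indole | CC1(C)OB(OC1(C)C)c1[nH]c2c(Br)ccc(Br)c2c1Cl
F6 | step 4 | tert-butyl 3,4,7-tribromoindoline-1-carboxylate (racemic) | CC(C)(C)OC(=O)N1CC(Br)c2c(Br)ccc(Br)c21
F7 | step 4 | tert-butyl 4,7-dibromo-1H-indole-1-carboxylate | CC(C)(C)OC(=O)n1ccc2c(Br)ccc(Br)c21
A1 | alternative 1 | 1,4-dibromo-2-nitrobenzene | O=[N+]([O-])c1cc(Br)ccc1Br
A2 | alternative 1 | 1,4-dibromo-2-nitrosobenzene | O=Nc1cc(Br)ccc1Br
A3 | alternative 2 | 3,6-dibromo-2-(bromoethynyl)aniline | Nc1c(Br)ccc(Br)c1C#CBr
A4 | alternative 2 | 3,6-dibromo-2-(2,2-dibromovinyl)aniline | Nc1c(Br)ccc(Br)c1C=C(Br)Br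
A5 | alternative 2 | 2-amino-3,6-dibromobenzaldehyde | Nc1c(Br)ccc(Br)c1C=O
A6 | alternative 3 | 5,8-dibromoquinoline | Brc1ccc(Br)c2ncccc12
A7 | alternative 3 | 5,8-dibromoquinoline 1-oxide | [O-][n+]1cccc2c(Br)ccc(Br)c12
A8 | alternative 3 | 6,9-dibromo-3,1-benzoxazepine | C1=Nc2c(Br)ccc(Br)c2C=CO1
A9 | alternative 3 | 4,7-dibromo-1H-indole-1-carbaldehyde | O=Cn1ccc2c(Br)ccc(Br)c12
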